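The α-methylene lactone (ring B) is disconnected at O–C8 and C11–C7 to a hydrogen malonate hung on the C6 oxygen (germacrane numbering) of an E-allylic alcohol. The target carries oxygen on both C6 and C8, flanking C7; the key step exploits this 1,3-dioxygenated triad. One trivalent-manganese/divalent-copper oxidation closes a sacrificial lactone (ring A, through O6) and ring B at once, and the single carbinol centre C6 sets C7 and C8. The precursor is an acyclic enyne malonate that already holds the 3(2H)-furanone. Ring A is then opened with decarboxylative methylenation, C6 is inverted while the epoxyangelate is installed, and ring-closing metathesis at C4=C5 completes the ten-membered ring.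

Key step: step 12

Remark: atoms are named by germacrane numbering (C1 furanone carbonyl; C3 furanone C–O; C4=C5 ring alkene; C6 acyloxy carbon; C7; C8 lactone C–O; C9; C10 quaternary carbon; C11, C12, C13 lactone α-carbon, carbonyl and exo-methylene); ring A is the temporary lactone through O6, ring B the α-methylene lactone of the target.

**Side chain (steps 1–3)**

Step 1
Reactants: 1 methyl (Z)-2-methylbut-2-enoate (methyl angelate)
Product: 2 (Z)-2-methylbut-2-en-1-ol
Conditions: iBu2AlH (2.2 equiv), CH2Cl2, −78 °C; aq. potassium sodium tartrate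
Reagents that add atoms: none
Why: 1,2-hydride reduction of the unsaturated ester with iBu2AlH should give the allylic alcohol with the Z geometry intact.

Step 2
Reactants: 2 (Z)-2-methylbut-2-en-1-ol
Product: 3 [(2R,3S)-2,3-dimethyloxiran-2-yl]methanol
Conditions: Ti(OiPr)4 (10 mol%), D-(−)-diethyl tartrate (12 mol%), tBuOOH (2 equiv), 4 Å MS, CH2Cl2, −20 °C
Reagents that add atoms: tert-butyl hydroperoxide CC(C)(C)OO
Why: Sharpless asymmetric epoxidation with the D-(−)-tartrate should deliver oxygen to the face that gives (2R,3S), while the Z alkene fixes the two methyl groups trans on the oxirane.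

Step 3
Reactants: 3 [(2R,3S)-2,3-dimethyloxiran-2-yl]methanol
Product: 4 (2S,3S)-2,3-dimethyloxirane-2-carboxylic acid ((2S,3S)-epoxyangelic acid)
Conditions: RuCl3·xH2O (2 mol%), NaIO4 (3 equiv), CCl4/MeCN/H2O, 23 °C
Reagents that add atoms: water O
Why: Ruthenium tetroxide oxidation of the primary alcohol should give the acid without opening the oxirane; the geometry is unchanged and the C2 descriptor becomes S only through the change in priorities.

**Main line (steps 4–16)**

Step 4
Reactants: 5 (R)-lactic acid; 6 pivalaldehyde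
Product: 7 (2R,5R)-2-tert-butyl-5-methyl-1,3-dioxolan-4-one
Conditions: p-TsOH (cat.), pentane, reflux, Dean–Stark; crystallisation of the cis isomer
Reagents that add atoms: pivalaldehyde CC(C)(C)C=O
Why: Acid-catalysed acetalisation should give mainly the cis dioxolanone, which stores the lactate configuration in the acetal carbon (self-regeneration of stereocentres).

Step 5
Reactants: 7 (2R,5R)-2-tert-butyl-5-methyl-1,3-dioxolan-4-one; 8 allyl bromide
Product: 9 (2R,5S)-2-tert-butyl-5-methyl-5-(prop-2-en-1-yl)-1,3-dioxolan-4-one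
Conditions: LiN(iPr)2, THF, −78 °C; then 8, −78 → −30 °C
Reagents that add atoms: allyl bromide C=CCBr
Why: Enolate alkylation anti to the tert-butyl group (self-regeneration of stereocentres) should form the C9–C10 bond and the quaternary centre C10 with the 10S configuration.

Step 6
Reactants: 9 (2R,5S)-2-tert-butyl-5-methyl-5-(prop-2-en-1-yl)-1,3-dioxolan-4-one; 10 2-methylbut-1-en-3-yne
Product: 12 (6S)-6-hydroxy-2,6-dimethylnona-1,8-dien-3-yn-5-one, via lithium hemiketal alkoxide 11 (not isolated)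
Conditions: 10, n-BuLi, THF, −78 °C; then 9, −78 °C; aq. NH4Cl, 23 °C
Reagents that add atoms: 2-methylbut-1-en-3-yne C=C(C)C#C
Why: 1,2-Addition of the lithium acetylide to the lactone-type carbonyl should stop at the tetrahedral alkoxide, which collapses on work-up with loss of pivalaldehyde to the α'-hydroxy ynone without touching C10.

Step 7
Reactants: 12 (6S)-6-hydroxy-2,6-dimethylnona-1,8-dien-3-yn-5-one
Product: 14 (2S)-2-methyl-5-(prop-1-en-2-yl)-2-(prop-2-en-1-yl)furan-3(2H)-one, via enaminone 13 (not isolated)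
Conditions: Et2NH (1.2 equiv), EtOH, 23 °C; then aq. AcOH
Reagents that add atoms: none
Why: Amine-mediated 3(2H)-furanone formation: conjugate addition of Et2NH to the ynone gives an enaminone, and the tertiary hydroxyl then displaces the amine by addition–elimination.

Step 8
Reactants: 14 (2S)-2-methyl-5-(prop-1-en-2-yl)-2-(prop-2-en-1-yl)furan-3(2H)-one; 15 crotonaldehyde
Product: 16 (2E)-4-[(2S)-2-methyl-3-oxo-5-(prop-1-en-2-yl)-2,3-dihydrofuran-2-yl]but-2-enal
Conditions: second-generation Hoveyda–Grubbs catalyst RuCl2(H2IMes)(=CH–C6H4-2-OiPr) (5 mol%), 15 (5 equiv), CH2Cl2, 40 °C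
Reagents that add atoms: crotonaldehyde C/C=C/C=O
Why: Olefin cross-metathesis of the terminal allyl group with crotonaldehyde should give the E-enal, the conjugated 1,1-disubstituted isopropenyl group staying out of the reaction.

Step 9
Reactants: 16 (2E)-4-[(2S)-2-methyl-3-oxo-5-(prop-1-en-2-yl)-2,3-dihydrofuran-2-yl]but-2-enal; 17 trimethylsilylacetylene
Product: 18 (2S)-2-[(2E,4S)-4-hydroxy-6-(trimethylsilyl)hex-2-en-5-yn-1-yl]-2-methyl-5-(prop-1-en-2-yl)furan-3(2H)-one
Conditions: 17 (3 equiv), Me2Zn (3 equiv), (R,R)-ProPhenol (10 mol%), Ph3PO (20 mol%), toluene, 4 °C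
Reagents that add atoms: trimethylsilylacetylene C[Si](C)(C)C#C
Why: Catalytic asymmetric zinc alkynylation of the enal (ProPhenol alkynylation, 1,2-addition) should set C6 as S under catalyst control, the ligand antipode being used if the sense proves opposite for this enal.

Step 10
Reactants: 18 (2S)-2-[(2E,4S)-4-hydroxy-6-(trimethylsilyl)hex-2-en-5-yn-1-yl]-2-methyl-5-(prop-1-en-2-yl)furan-3(2H)-one
Product: 19 (2S)-2-[(2E,4S)-4-hydroxyhex-2-en-5-yn-1-yl]-2-methyl-5-(prop-1-en-2-yl)furan-3(2H)-one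
Conditions: K2CO3 (0.2 equiv), MeOH, 0 °C
Reagents that add atoms: none
Why: Base-catalysed protodesilylation of the alkynylsilane should free the terminal alkyne without affecting the carbinol centre.

Step 11
Reactants: 19 (2S)-2-[(2E,4S)-4-hydroxyhex-2-en-5-yn-1-yl]-2-methyl-5-(prop-1-en-2-yl)furan-3(2H)-one; 20 Meldrum's acid
Product: 21 3-oxo-3-{[(3S,4E)-6-[(2S)-2-methyl-3-oxo-5-(prop-1-en-2-yl)-2,3-dihydrofuran-2-yl]hex-4-en-1-yn-3-yl]oxy}propanoic acid
Conditions: 20 (1.2 equiv), toluene, 90 °C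
Reagents that add atoms: Meldrum's acid CC1(C)OC(=O)CC(=O)O1
Why: Ring-opening acylation of the alcohol by Meldrum's acid with loss of acetone should give the malonic half ester directly, with retention at C6.

Step 12
Reactants: 21 3-oxo-3-{[(3S,4E)-6-[(2S)-2-methyl-3-oxo-5-(prop-1-en-2-yl)-2,3-dihydrofuran-2-yl]hex-4-en-1-yn-3-yl]oxy}propanoic acid
Product: 22 (1S,4S,5R,6S)-4-ethynyl-6-{[(2S)-2-methyl-3-oxo-5-(prop-1-en-2-yl)-2,3-dihydrofuran-2-yl]methyl}-3,7-dioxabicyclo[3.3.0]octane-2,8-dione
Conditions: Mn(OAc)3·2H2O (2.2 equiv), Cu(OAc)2·H2O (1.0 equiv), AcOH, Ar, 25 → 45 °C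
Reagents that add atoms: none
Why: Mn(OAc)3 oxidises the enolised malonic half ester to the electrophilic C11 radical, which closes onto C7 through the O6 ester tether (C11–C7, ring A); divalent copper then oxidises the secondary C8 radical and the free carboxyl group captures the resulting alkylcopper or cation (O–C8, ring B). The closest known reaction type is the trivalent-manganese/divalent-copper oxidative cyclisation–lactonisation of allylic malonates to 3,7-dioxabicyclo[3.3.0]octane-2,8-diones (oxidative double annulation). Ring A closes by radical 5-exo-trig addition and ring B by polar 5-exo capture of the oxidised C8 centre by the γ-carboxyl group. C7 is set by C6 (ethynyl pseudo-equatorial in the chair-like transition state, hence trans in ring A), C11 by the obligatory cis ring fusion, and C8 by the C9 chain taking the convex face, which makes the C7/C8 lactone trans as in the target whatever the alkene geometry. The step needs site selectivity for C7=C8 over the alkyne and the isopropenyl group, which the 5-exo tether and the more electron-rich dialkyl alkene should secure, and regioselectivity (carbon to C7, oxygen to C8), which the tether length secures.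

Step 13
Reactants: 22 (1S,4S,5R,6S)-4-ethynyl-6-{[(2S)-2-methyl-3-oxo-5-(prop-1-en-2-yl)-2,3-dihydrofuran-2-yl]methyl}-3,7-dioxabicyclo[3.3.0]octane-2,8-dione; 23 formaldehyde
Product: 26 (2S)-2-{[(2S,3S)-3-[(1S)-1-hydroxyprop-2-yn-1-yl]-4-methylidene-5-oxooxolan-2-yl]methyl}-2-methyl-5-(prop-1-en-2-yl)furan-3(2H)-one, via carboxy lactone 24 (not isolated), via Mannich base 25 (not isolated)
Conditions: LiOH (1.1 equiv), THF/H2O, 0 °C; then AcOH (to pH 6), 37% aq. HCHO, Et2NH, 23 → 50 °C
Reagents that add atoms: formaldehyde C=O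
Why: Saponification should open ring A in preference (the propargylic O6 alkoxide is the better leaving group and translactonisation moves the acyl group to the less acidic O8), and the α-carboxy lactone then undergoes decarboxylative Mannich methylenation to the α-methylene lactone.

Step 14
Reactants: 26 (2S)-2-{[(2S,3S)-3-[(1S)-1-hydroxyprop-2-yn-1-yl]-4-methylidene-5-oxooxolan-2-yl]methyl}-2-methyl-5-(prop-1-en-2-yl)furan-3(2H)-one; 4 (2S,3S)-2,3-dimethyloxirane-2-carboxylic acid
Product: 27 (1R)-1-[(2S,3R)-2-{[(2S)-2-methyl-3-oxo-5-(prop-1-en-2-yl)-2,3-dihydrofuran-2-yl]methyl}-4-methylidene-5-oxooxolan-3-yl]prop-2-yn-1-yl (2S,3S)-2,3-dimethyloxirane-2-carboxylate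
Conditions: 4 (1.5 equiv), PPh3, iPrO2C–N=N–CO2iPr (DIAD), toluene, 0 → 23 °C
Reagents that add atoms: (2S,3S)-2,3-dimethyloxirane-2-carboxylic acid OC(=O)[C@@]1(C)O[C@H]1C
Why: Mitsunobu esterification (SN2 at the activated propargylic carbon) should invert C6 to the configuration of the target while installing the epoxyangelate, propargylic alcohols normally giving clean inversion.

Step 15
Reactants: 27 (1R)-1-[(2S,3R)-2-{[(2S)-2-methyl-3-oxo-5-(prop-1-en-2-yl)-2,3-dihydrofuran-2-yl]methyl}-4-methylidene-5-oxooxolan-3-yl]prop-2-yn-1-yl (2S,3S)-2,3-dimethyloxirane-2-carboxylate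
Product: 28 (1S)-1-[(2S,3R)-2-{[(2S)-2-methyl-3-oxo-5-(prop-1-en-2-yl)-2,3-dihydrofuran-2-yl]methyl}-4-methylidene-5-oxooxolan-3-yl]prop-2-en-1-yl (2S,3S)-2,3-dimethyloxirane-2-carboxylate
Conditions: H2 (1 atm), Pd/CaCO3 poisoned with Pb(OAc)2 (Lindlar catalyst), quinoline, EtOAc, 0 °C, stopped after 1 equiv H2
Reagents that add atoms: none
Why: Lindlar semi-hydrogenation should stop at the vinyl group because the terminal alkyne binds the poisoned palladium far more strongly than the conjugated 1,1-disubstituted alkenes present.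

Step 16
Reactants: 28 (1S)-1-[(2S,3R)-2-{[(2S)-2-methyl-3-oxo-5-(prop-1-en-2-yl)-2,3-dihydrofuran-2-yl]methyl}-4-methylidene-5-oxooxolan-3-yl]prop-2-en-1-yl (2S,3S)-2,3-dimethyloxirane-2-carboxylate
Product: 29 (6S,7R,8S,10S)-6-[(2S,3S)-2,3-epoxy-2-methylbutanoyloxy]-1-oxo-3,10-epoxygermacra-2,4(Z),11(13)-trien-12,8-olide (CNP0258430.1)
Conditions: second-generation Hoveyda–Grubbs catalyst (20 mol%), 1,4-benzoquinone (cat.), toluene (1 mM), 100 °C
Reagents that add atoms: none
Why: Ring-closing olefin metathesis between the C6 vinyl group and the isopropenyl group on C3 should form the trisubstituted C4=C5 alkene and the ten-membered carbocycle, the ring allowing only the Z geometry and loss of ethylene driving the closure.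

**Compound list**

1 | methyl (Z)-2-methylbut-2-enoate (methyl angelate) | C/C=C(/C)C(=O)OC | starting material
2 | (Z)-2-methylbut-2-en-1-ol | C/C=C(/C)CO | intermediate
3 | [(2R,3S)-2,3-dimethyloxiran-2-yl]methanol | OC[C@@]1(C)O[C@H]1C | intermediate
4 | (2S,3S)-2,3-dimethyloxirane-2-carboxylic acid ((2S,3S)-epoxyangelic acid) | OC(=O)[C@@]1(C)O[C@H]1C | intermediate
5 | (R)-lactic acid | C[C@@H](O)C(=O)O | starting material
6 | pivalaldehyde | CC(C)(C)C=O | starting material
7 | (2R,5R)-2-tert-butyl-5-methyl-1,3-dioxolan-4-one (cis) | C[C@H]1O[C@@H](C(C)(C)C)OC1=O | intermediate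
8 | allyl bromide | C=CCBr | starting material
9 | (2R,5S)-2-tert-butyl-5-methyl-5-(prop-2-en-1-yl)-1,3-dioxolan-4-one | C=CC[C@]1(C)O[C@@H](C(C)(C)C)OC1=O | intermediate
10 | 2-methylbut-1-en-3-yne | C=C(C)C#C | starting material
11 | lithium 2-tert-butyl-5-methyl-4-(3-methylbut-3-en-1-yn-1-yl)-5-(prop-2-en-1-yl)-1,3-dioxolan-4-olate (C2 and C5 as in 9; C4 mixed) | C=CC[C@]1(C)O[C@@H](C(C)(C)C)OC1([O-])C#CC(C)=C.[Li+] | intermediate
12 | (6S)-6-hydroxy-2,6-dimethylnona-1,8-dien-3-yn-5-one | C=CC[C@](C)(O)C(=O)C#CC(C)=C | intermediate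
13 | (6S)-3-(diethylamino)-6-hydroxy-2,6-dimethylnona-1,3,8-trien-5-one (enaminone; alkene geometry not defined) | C=CC[C@](C)(O)C(=O)C=C(N(CC)CC)C(C)=C | intermediate
14 | (2S)-2-methyl-5-(prop-1-en-2-yl)-2-(prop-2-en-1-yl)furan-3(2H)-one | C=CC[C@]1(C)OC(=CC1=O)C(C)=C | intermediate
15 | crotonaldehyde | C/C=C/C=O | starting material
16 | (2E)-4-[(2S)-2-methyl-3-oxo-5-(prop-1-en-2-yl)-2,3-dihydrofuran-2-yl]but-2-enal | O=C/C=C/C[C@]1(C)OC(=CC1=O)C(C)=C | intermediate
17 | trimethylsilylacetylene | C[Si](C)(C)C#C | starting material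
18 | (2S)-2-[(2E,4S)-4-hydroxy-6-(trimethylsilyl)hex-2-en-5-yn-1-yl]-2-methyl-5-(prop-1-en-2-yl)furan-3(2H)-one | C[Si](C)(C)C#C[C@@H](O)/C=C/C[C@]1(C)OC(=CC1=O)C(C)=C | intermediate
19 | (2S)-2-[(2E,4S)-4-hydroxyhex-2-en-5-yn-1-yl]-2-methyl-5-(prop-1-en-2-yl)furan-3(2H)-one | C#C[C@@H](O)/C=C/C[C@]1(C)OC(=CC1=O)C(C)=C | intermediate
20 | Meldrum's acid (2,2-dimethyl-1,3-dioxane-4,6-dione) | CC1(C)OC(=O)CC(=O)O1 | starting material
21 | 3-oxo-3-{[(3S,4E)-6-[(2S)-2-methyl-3-oxo-5-(prop-1-en-2-yl)-2,3-dihydrofuran-2-yl]hex-4-en-1-yn-3-yl]oxy}propanoic acid (hydrogen malonate of 19) | C#C[C@@H](OC(=O)CC(=O)O)/C=C/C[C@]1(C)OC(=CC1=O)C(C)=C | intermediate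
22 | (1S,4S,5R,6S)-4-ethynyl-6-{[(2S)-2-methyl-3-oxo-5-(prop-1-en-2-yl)-2,3-dihydrofuran-2-yl]methyl}-3,7-dioxabicyclo[3.3.0]octane-2,8-dione (cis-fused bis-lactone; both substituents exo; ring A = O3/C4 side, ring B = C6/O7 side) | C#C[C@H]1OC(=O)[C@@H]2C(=O)O[C@@H](C[C@]3(C)OC(=CC3=O)C(C)=C)[C@H]12 | intermediate
23 | formaldehyde | C=O | starting material
24 | (2S,3S)-3-[(1S)-1-hydroxyprop-2-yn-1-yl]-2-{[(2S)-2-methyl-3-oxo-5-(prop-1-en-2-yl)-2,3-dihydrofuran-2-yl]methyl}-5-oxooxolane-4-carboxylic acid (lithium salt in the flask; C4 epimerisable) | OC(=O)[C@@H]1C(=O)O[C@@H](C[C@]2(C)OC(=CC2=O)C(C)=C)[C@@H]1[C@H](O)C#C | intermediate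
25 | (2S,3S)-4-[(diethylamino)methyl]-3-[(1S)-1-hydroxyprop-2-yn-1-yl]-2-{[(2S)-2-methyl-3-oxo-5-(prop-1-en-2-yl)-2,3-dihydrofuran-2-yl]methyl}-5-oxooxolane-4-carboxylic acid (Mannich base; C4 not defined) | CCN(CC)CC1(C(=O)O)C(=O)O[C@@H](C[C@]2(C)OC(=CC2=O)C(C)=C)[C@@H]1[C@H](O)C#C | intermediate
26 | (2S)-2-{[(2S,3S)-3-[(1S)-1-hydroxyprop-2-yn-1-yl]-4-methylidene-5-oxooxolan-2-yl]methyl}-2-methyl-5-(prop-1-en-2-yl)furan-3(2H)-one | C=C1C(=O)O[C@@H](C[C@]2(C)OC(=CC2=O)C(C)=C)[C@@H]1[C@H](O)C#C | intermediate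
27 | (1R)-1-[(2S,3R)-2-{[(2S)-2-methyl-3-oxo-5-(prop-1-en-2-yl)-2,3-dihydrofuran-2-yl]methyl}-4-methylidene-5-oxooxolan-3-yl]prop-2-yn-1-yl (2S,3S)-2,3-dimethyloxirane-2-carboxylate | C=C1C(=O)O[C@@H](C[C@]2(C)OC(=CC2=O)C(C)=C)[C@@H]1[C@@H](OC(=O)[C@@]3(C)O[C@H]3C)C#C | intermediate
28 | (1S)-1-[(2S,3R)-2-{[(2S)-2-methyl-3-oxo-5-(prop-1-en-2-yl)-2,3-dihydrofuran-2-yl]methyl}-4-methylidene-5-oxooxolan-3-yl]prop-2-en-1-yl (2S,3S)-2,3-dimethyloxirane-2-carboxylate | C=C1C(=O)O[C@@H](C[C@]2(C)OC(=CC2=O)C(C)=C)[C@@H]1[C@@H](OC(=O)[C@@]3(C)O[C@H]3C)C=C | intermediate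
29 | (6S,7R,8S,10S)-6-[(2S,3S)-2,3-epoxy-2-methylbutanoyloxy]-1-oxo-3,10-epoxygermacra-2,4(Z),11(13)-trien-12,8-olide (CNP0258430.1) | C=C1C(=O)O[C@H]2C[C@]3(C)OC(=CC3=O)/C(C)=C\[C@H](OC(=O)[C@@]3(C)O[C@H]3C)[C@H]12 | target

**Totals**

Total step count: 16. Longest linear sequence: 13 steps (steps 4–16, from (R)-lactic acid); steps 1–3 make the side-chain acid 4.

**Steps most likely to fail**

1. Step 12 (key step). The 5-exo closure through the ester tether may be slow because the reactive ester rotamer is disfavoured. The malonyl radical may also add to the alkyne or the isopropenyl unit, and the trans preference in ring A may be only moderate because the ethynyl group is small. Fallback, setting out from 19: acylation with methyl malonyl chloride (pyridine, CH2Cl2, 0 °C) should give the mixed methyl malonate F1. Titanium-mediated iodocarbocyclisation of F1 (Ti(OtBu)4, I2, CuO, CH2Cl2) should close ring A by anti addition of the malonate carbon and iodine across the E alkene, giving the iodo lactone F2. Heating F2 in DMF should let the ester carbonyl displace iodide at C8 with inversion and loss of iodomethane; this closes ring B stereospecifically (net syn addition, trans lactone) and comes back to the route at 22.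

2. Step 16. Ring closure may stall through slow initiation at the 1,1-disubstituted alkene and strain in the forming bicycle, while the vinyl group oligomerises or the methylene lactone enters cross-metathesis. Fallback, setting out from 26: Lindlar semi-hydrogenation should give the vinyl carbinol F3. Ring-closing metathesis of F3, whose free and unhindered allylic hydroxyl should speed loading of the ruthenium alkylidene, should give the macrocyclic 6-epi alcohol F4. Mitsunobu esterification of F4 with 4 then inverts C6 on the macrocycle and comes back at 29.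

3. Step 13. Hydroxide may attack the wrong lactone carbonyl or open both rings, and ring A may re-close on acidification before the Mannich step. Fallback, setting out from 22: equilibrating transesterification (NaOMe, 1 equiv, MeOH, 0 → 23 °C) should place the ring acyl group on the less acidic O8 and leave the propargylic alcohol free, giving the methoxycarbonyl lactone F5 under thermodynamic control. Saponification of the methyl ester (LiOH, then mild acid to re-close ring B) and decarboxylative Mannich methylenation (HCHO, Et2NH) come back at 26.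

Further compounds
F1 | step 12 | methyl (3S,4E)-6-[(2S)-2-methyl-3-oxo-5-(prop-1-en-2-yl)-2,3-dihydrofuran-2-yl]hex-4-en-1-yn-3-yl propanedioate | C#C[C@@H](OC(=O)CC(=O)OC)/C=C/C[C@]1(C)OC(=CC1=O)C(C)=C
F2 | step 12 | methyl (4S,5S)-5-ethynyl-4-{(1R)-1-iodo-2-[(2S)-2-methyl-3-oxo-5-(prop-1-en-2-yl)-2,3-dihydrofuran-2-yl]ethyl}-2-oxooxolane-3-carboxylate (C3 epimerisable) | C#C[C@H]1OC(=O)C(C(=O)OC)[C@@H]1[C@H](I)C[C@]2(C)OC(=CC2=O)C(C)=C
F3 | step 16 | (2S)-2-{[(2S,3S)-3-[(1R)-1-hydroxyprop-2-en-1-yl]-4-methylidene-5-oxooxolan-2-yl]methyl}-2-methyl-5-(prop-1-en-2-yl)furan-3(2H)-one | C=C1C(=O)O[C@@H](C[C@]2(C)OC(=CC2=O)C(C)=C)[C@@H]1[C@H](O)C=C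
F4 | step 16 | (6R,7S,8S,10S)-6-hydroxy-1-oxo-3,10-epoxygermacra-2,4(Z),11(13)-trien-12,8-olide (6-epi alcohol) | C=C1C(=O)O[C@H]2C[C@]3(C)OC(=CC3=O)/C(C)=C\[C@@H](O)[C@H]12
F5 | step 13 | methyl (2S,3S)-3-[(1S)-1-hydroxyprop-2-yn-1-yl]-2-{[(2S)-2-methyl-3-oxo-5-(prop-1-en-2-yl)-2,3-dihydrofuran-2-yl]methyl}-5-oxooxolane-4-carboxylate (C4 epimerisable) | COC(=O)[C@@H]1C(=O)O[C@@H](C[C@]2(C)OC(=CC2=O)C(C)=C)[C@@H]1[C@H](O)C#C
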